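**Retrosynthetic overview**

1. The route rests on the seven-membered ring C5–C6–C7–C8–C9–C10 (closed through the cyclobutane). Its oxygens at C7 and C9 are anti, carry two different esters on either side of the C8 methylene, and sit between the quaternary carbons C6 and C10. So 28 ⇒ alcohol 25 (senecioylation of O9) ⇒ keto aldehyde 21, by a C7–C8 aldol with hydride delivery to C9 from a tiglaldehyde hemiacetal on O7.
2. 21 ⇒ triol 19 ⇒ lactone 17, in which O9–C7(=O) ties C6 and C9 on one face. The C5–C6 bond comes from an isobutyrate held on O9 adding to a C5 cyclobutanone, followed by removal of the C5 oxygen.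
3. Cyclobutanone 13 (bicyclo[3.1.1]heptan-6-one) ⇒ acyclic dienoic acid 10 by intramolecular vinylketene–alkene [2+2]. The (E) alkene fixes C10, and the C1 silyl ether fixes the absolute sense of C4, C10 and C11.
4. 10 ⇒ enal 5 + senecioate dienolate 7 (vinylogous aldol); 5 comes from (S)-but-3-yn-2-ol by carboalumination.
5. Ring order: cyclobutane and six-membered ring together (step 8), temporary lactone (step 9), seven-membered carbocycle last (step 14).

Key step: step 14

Numbering: cage atoms carry longipinane numbers in every intermediate (C1 carbonyl carbon, C2=C3 alkene with CH3 on C3, C4 and C11 bridgeheads, C5 cyclobutane CH, C6 C(CH3)2, C7, C8, C9, C10 quaternary cyclobutane carbon).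

Assumption: the sense of induction of the chiral bisphosphoramide in step 5 is taken as written; if it proves opposite, its mirror-image catalyst is used and nothing else changes. In step 14 the enantiomer of the binaphthoxide complex is chosen to deliver 25.

Remark: the C9 carbinol centre from 1 is a spectator that is destroyed in step 13. The (S) form is chosen so that its inside-alkoxy preference favours the same alkene face in step 8 as the C1 silyl ether does.

**Route**

Step 1
Reactants: 1 (S)-but-3-yn-2-ol
Product: 3 (2E,4S)-3-methylpent-2-ene-1,4-diol, via alkenylalane 2 (not isolated)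
Conditions: Me3Al (3 equiv), Cp2ZrCl2 (0.25 equiv), CH2Cl2, 0 °C to rt; evaporate; n-BuLi, THF/hexane, 0 °C; (CH2O)n, rt
Reagents that add atoms: trimethylaluminium, C[Al](C)C; formaldehyde (as paraformaldehyde), C=O
Why: Zirconium-catalysed syn carboalumination (Negishi) puts CH3 on the internal alkyne carbon and aluminium on the terminus, and hydroxymethylation of the alanate with retention gives the (E) alkene (C9 trans to C1) that later defines C10, while the carbinol centre is untouched.

Step 2
Reactants: 3 (2E,4S)-3-methylpent-2-ene-1,4-diol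
Product: 4 (2E,4S)-4-hydroxy-3-methylpent-2-enal
Conditions: TEMPO (10 mol %), PhI(OAc)2 (1.1 equiv), CH2Cl2, rt
Reagents that add atoms: none
Why: Oxoammonium (TEMPO) oxidation takes the primary allylic alcohol much faster than the hindered secondary one, and the (E) geometry keeps the hydroxy enal from closing to a lactol.

Step 3
Reactants: 4 (2E,4S)-4-hydroxy-3-methylpent-2-enal
Product: 5 (2S,3E)-3-methyl-5-oxopent-3-en-2-yl 2-methylpropanoate
Conditions: 2-methylpropanoyl chloride, pyridine, DMAP (cat.), CH2Cl2, 0 °C
Reagents that add atoms: 2-methylpropanoyl chloride, CC(C)C(Cl)=O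
Why: Standard DMAP-catalysed acylation installs the isobutyrate, which protects O9 and later supplies C6, its two methyls and C7.

Step 4
Reactants: 6 methyl 3-methylbut-2-enoate
Product: 7 tert-butyl[(1-methoxy-3-methylbuta-1,3-dien-1-yl)oxy]dimethylsilane
Conditions: LiN(iPr)2, THF/DMPU, −78 °C; t-BuMe2SiCl
Reagents that add atoms: tert-butylchlorodimethylsilane, CC(C)(C)[Si](C)(C)Cl
Why: γ-Deprotonation of the senecioate and O-silylation of the dienolate give the silyl ketene acetal used in vinylogous Mukaiyama aldol reactions.

Step 5
Reactants: 5 (2S,3E)-3-methyl-5-oxopent-3-en-2-yl 2-methylpropanoate; 7 silyl dienolate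
Product: 8 methyl (2E,5S,6E,8S)-5-hydroxy-3,7-dimethyl-8-[(2-methylpropanoyl)oxy]nona-2,6-dienoate
Conditions: SiCl4 (1.1 equiv), (S,S)-1,1'-binaphthyl-2,2'-diamine-derived bisphosphoramide (5 mol %), iPr2NEt (10 mol %), CH2Cl2, −78 °C; aq. NaHCO3/KF
Reagents that add atoms: silyl dienolate 7, COC(O[Si](C)(C)C(C)(C)C)=CC(C)=C
Why: The Lewis-base-activated SiCl4 vinylogous Mukaiyama aldol should add the γ-carbon of the dienolate to the Si face of the conjugated aldehyde under catalyst control and set the C1 carbinol (5S), with the 2E enoate expected from the open transition state (any 2Z ester lactonises and is removed) and the remote C9 centre not interfering.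

Step 6
Reactants: 8 methyl (2E,5S,6E,8S)-5-hydroxy-3,7-dimethyl-8-[(2-methylpropanoyl)oxy]nona-2,6-dienoate
Product: 9 methyl (2E,5S,6E,8S)-5-[(tert-butyldimethylsilyl)oxy]-3,7-dimethyl-8-[(2-methylpropanoyl)oxy]nona-2,6-dienoate
Conditions: t-BuMe2SiOTf, 2,6-lutidine, CH2Cl2, −78 °C
Reagents that add atoms: tert-butyldimethylsilyl triflate, CC(C)(C)[Si](C)(C)OS(=O)(=O)C(F)(F)F
Why: Routine silylation gives the bulky C1 ether that protects O1 and later steers the cycloaddition.

Step 7
Reactants: 9 silyl ether methyl ester
Product: 10 (2E,5S,6E,8S)-5-[(tert-butyldimethylsilyl)oxy]-3,7-dimethyl-8-[(2-methylpropanoyl)oxy]nona-2,6-dienoic acid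
Conditions: Me3SnOH (4 equiv), 1,2-dichloroethane, 80 °C; dilute aq. HCl wash
Reagents that add atoms: none
Why: Trimethyltin hydroxide cleaves methyl esters under neutral conditions and leaves the hindered secondary isobutyrate, the silyl ether and both alkene geometries untouched (chemoselective ester hydrolysis).

Step 8
Reactants: 10 dienoic acid
Product: 13 (1S)-1-[4-(tert-butyldimethylsilyloxy)-7-methyl-2-methylidene-6-oxobicyclo[3.1.1]heptan-7-yl]ethyl 2-methylpropanoate, via acid chloride 11 (not isolated), via vinylketene 12 (not isolated)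
Conditions: 1-chloro-N,N,2-trimethylpropenylamine, CH2Cl2, 0 °C to rt; then slow addition to Et3N (3 equiv), toluene, 110 °C, high dilution
Reagents that add atoms: none
Why: Dehydrochlorination through the C3 methyl (cis to the acyl group in the 2E acid) gives the vinylketene, whose intramolecular ketene–alkene [2+2] cycloaddition bonds the ketene carbonyl carbon (C5) to the less substituted alkene carbon C11 and the α-carbon C4 to the tertiary C10 (bridged mode, as with geranic and farnesic acid chlorides); addition is suprafacial on the (E) alkene, so the C10 methyl ends toward the C1–C3 bridge and C9 on the C5 side, and the C1 silyloxy group avoids allylic 1,3-strain with that methyl and ends on the side of the C5 bridge, which fixes the absolute configuration of C4, C10 and C11.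

Step 9
Reactants: 13 bicyclic cyclobutanone
Product: 16 tertiary methyl oxalate of the C5-hydroxy lactone, via lithium ester enolate 14 (not isolated), via lithium aldolate 15 (not isolated)
Conditions: lithium 2,2,6,6-tetramethylpiperidide (1.1 equiv), THF, −78 °C; then ClC(=O)CO2Me, −78 to −40 °C
Reagents that add atoms: methyl chlorooxoacetate, COC(=O)C(Cl)=O
Why: The cyclobutanone has only bridgehead α-hydrogens, so the hindered amide deprotonates only the isobutyrate, whose enolate, held on O9, can reach C5 only from the C10 face (intramolecular ester-enolate aldol closing the seven-membered lactone and forming C5–C6), and the tertiary alkoxide, a 2-alkenylcyclobutoxide, is acylated cold at once before it can fragment.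

Step 10
Reactants: 16 tertiary methyl oxalate
Product: 17 lactone with C5–H and the C1 silyl ether
Conditions: Bu3SnH (3 equiv, 0.3 M), AIBN (cat.), toluene, 110 °C
Reagents that add atoms: none
Why: Barton–McCombie-type radical deoxygenation of a tertiary methyl oxalate gives the C5 radical, which can take hydrogen only from the face opposite the lactone bridge, so H5 points to the C1–C3 bridge and C6 stays on the C10 side (the high tin hydride concentration is meant to outpace cyclobutyl ring opening).

Step 11
Reactants: 17 silyl ether lactone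
Product: 18 C1-hydroxy lactone
Conditions: Bu4NF, THF, rt
Reagents that add atoms: none
Why: Fluoride desilylation frees the C1 alcohol without touching the hindered lactone.

Step 12
Reactants: 18 C1-hydroxy lactone
Product: 19 triol (C1–OH, primary C7–OH, secondary C9–OH)
Conditions: LiAlH4, THF, 0 °C to reflux; Fieser work-up
Reagents that add atoms: none
Why: Hydride reduction opens the lactone into a primary alcohol at C7 and a secondary alcohol at C9, which differentiates the two carbons by oxidation level without protecting groups.

Step 13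
Reactants: 19 triol
Product: 21 keto aldehyde (C1 enone with C9 acetyl and C7 formyl), via exocyclic-alkene keto aldehyde 20 (not isolated)
Conditions: (COCl)2, DMSO, CH2Cl2, −78 °C; Et3N, −78 to 0 °C; then DBU (0.2 equiv), 0 °C, short
Reagents that add atoms: none
Why: Swern oxidation activates all three hydroxyls at low temperature, so the C7 aldehyde never meets a free C9 hydroxyl (no lactol and no lactone), and base then moves the exocyclic C3 alkene into conjugation with the C1 ketone through the doubly activated C2 hydrogens.

Step 14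
Reactants: 21 keto aldehyde; 22 tiglaldehyde [(E)-2-methylbut-2-enal]
Product: 25 C7 tiglate with free C9 alcohol, via C7 aldolate 23 (not isolated), via tiglaldehyde hemiacetal 24 (not isolated)
Conditions: LaLi3(binaphthoxide)3 (20 mol %, its enantiomer chosen for the 7R product), 22 (3 equiv), THF, 0 °C to rt
Reagents that add atoms: tiglaldehyde 22, C/C=C(\C)C=O
Why: Proposed new method: the lanthanum–lithium binaphthoxide acts as Brønsted base and Lewis acid, so the C8 enolate of the methyl ketone adds reversibly to the C7 aldehyde held cis to it across the cyclobutane [7-(enolexo)-exo-trig closure of the ring C5–C6–C7–C8–C9–C10], the C7 alkoxide adds to tiglaldehyde, and the metal-bound hemiacetal passes its hydride to the C9 ketone through a six-membered chair, which is irreversible and leaves the tigloyl group on O7. The closest known reactions are the binaphthoxide-catalysed aldol–Tishchenko coupling of aryl ketones with two equivalents of one aldehyde and the Evans–Tishchenko reduction of β-hydroxy ketones; a ring-closing aldol coupled to hydride transfer from a second, conjugated aldehyde is not established. C9 is set by the chair hemiacetal transition state, which delivers hydride from the face of O7 and gives the anti diol. C7 is set by the chiral complex, which must select one of the two aldolates that interconvert by retro-aldol, because the cage is nearly mirror-symmetric about the new ring. Chemoselectivity rests on the substrate: C7 has no α-hydrogen, the enone can enolise only through bridgehead C11 or harmlessly through the C3 methyl, and the C8 enolate cannot reach C1 or C3, which lie trans to the acetyl group on the cyclobutane. The trans placement of O7 and O9 on the ring should also hold back acyl migration.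

Step 15
Reactants: 25 C7 tiglate C9 alcohol; 26 3-methylbut-2-enoic acid
Product: 28 CNP0257816.1, via mixed anhydride 27 (not isolated)
Conditions: 26, 2,4,6-trichlorobenzoyl chloride, Et3N (1 equiv), THF, rt; then 25, DMAP, toluene, rt to 40 °C
Reagents that add atoms: 3-methylbut-2-enoic acid 26, CC(C)=CC(=O)O
Why: Yamaguchi esterification through the mixed anhydride acylates the hindered neopentyl-type C9 alcohol, with no excess triethylamine so that the senecioyl group is not deconjugated through its vinylketene.

**Compound list**

1 | (S)-but-3-yn-2-ol | C[C@H](O)C#C | starting material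
2 | dimethylaluminium (2S,3E)-4-(dimethylalumanyl)-3-methylbut-3-en-2-olate | C[C@H](O[Al](C)C)/C(C)=C/[Al](C)C | intermediate (not isolated)
3 | (2E,4S)-3-methylpent-2-ene-1,4-diol | C[C@H](O)/C(C)=C/CO | intermediate
4 | (2E,4S)-4-hydroxy-3-methylpent-2-enal | C[C@H](O)/C(C)=C/C=O | intermediate
5 | (2S,3E)-3-methyl-5-oxopent-3-en-2-yl 2-methylpropanoate | CC(C)C(=O)O[C@@H](C)/C(C)=C/C=O | intermediate
6 | methyl 3-methylbut-2-enoate | COC(=O)C=C(C)C | starting material
7 | tert-butyl[(1-methoxy-3-methylbuta-1,3-dien-1-yl)oxy]dimethylsilane (C1 geometry immaterial) | COC(O[Si](C)(C)C(C)(C)C)=CC(C)=C | intermediate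
8 | methyl (2E,5S,6E,8S)-5-hydroxy-3,7-dimethyl-8-[(2-methylpropanoyl)oxy]nona-2,6-dienoate | COC(=O)/C=C(\C)C[C@H](O)/C=C(\C)[C@H](C)OC(=O)C(C)C | intermediate
9 | methyl (2E,5S,6E,8S)-5-[(tert-butyldimethylsilyl)oxy]-3,7-dimethyl-8-[(2-methylpropanoyl)oxy]nona-2,6-dienoate | COC(=O)/C=C(\C)C[C@H](O[Si](C)(C)C(C)(C)C)/C=C(\C)[C@H](C)OC(=O)C(C)C | intermediate
10 | (2E,5S,6E,8S)-5-[(tert-butyldimethylsilyl)oxy]-3,7-dimethyl-8-[(2-methylpropanoyl)oxy]nona-2,6-dienoic acid | OC(=O)/C=C(\C)C[C@H](O[Si](C)(C)C(C)(C)C)/C=C(\C)[C@H](C)OC(=O)C(C)C | intermediate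
11 | acid chloride of 10 | ClC(=O)/C=C(\C)C[C@H](O[Si](C)(C)C(C)(C)C)/C=C(\C)[C@H](C)OC(=O)C(C)C | intermediate (not isolated)
12 | vinylketene: (5S,6E,8S)-5-silyloxy-7-methyl-3-methylidene-8-(isobutyryloxy)nona-1,6-dien-1-one | O=C=CC(=C)C[C@H](O[Si](C)(C)C(C)(C)C)/C=C(\C)[C@H](C)OC(=O)C(C)C | intermediate (not isolated)
13 | bicyclo[3.1.1]heptan-6-one: C5 ketone, C3 methylidene, C1 OTBS on the side of the C5 bridge, C10 methyl toward the C1–C3 bridge, C10 (1S)-1-(isobutyryloxy)ethyl on the C5 side | CC(C)C(=O)O[C@@H](C)[C@@]1(C)[C@H]2C(=O)[C@@H]1C(=C)C[C@@H]2O[Si](C)(C)C(C)(C)C | intermediate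
14 | lithium enolate of the isobutyrate of 13 | [Li+].CC(C)=C([O-])O[C@@H](C)[C@@]1(C)[C@H]2C(=O)[C@@H]1C(=C)C[C@@H]2O[Si](C)(C)C(C)(C)C | intermediate (not isolated)
15 | lithium aldolate: seven-membered lactone O9–C7(=O)–C6(CH3)2–C5, C5 alkoxide toward the C1–C3 bridge | [Li+].C[C@@H]1OC(=O)C(C)(C)[C@@]2([O-])[C@@H]3C(=C)C[C@H](O[Si](C)(C)C(C)(C)C)[C@H]2[C@]13C | intermediate (not isolated)
16 | methyl oxalate of the C5 tertiary alcohol of the lactone | C[C@@H]1OC(=O)C(C)(C)[C@@]2(OC(=O)C(=O)OC)[C@@H]3C(=C)C[C@H](O[Si](C)(C)C(C)(C)C)[C@H]2[C@]13C | intermediate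
17 | lactone with C5–H (H toward the C1–C3 bridge), C1 OTBS, C3 methylidene | C[C@@H]1OC(=O)C(C)(C)[C@H]2[C@@H]3C(=C)C[C@H](O[Si](C)(C)C(C)(C)C)[C@H]2[C@]13C | intermediate
18 | C1-hydroxy lactone | C[C@@H]1OC(=O)C(C)(C)[C@H]2[C@@H]3C(=C)C[C@H](O)[C@H]2[C@]13C | intermediate
19 | triol: C1–OH, C5 CMe2CH2OH, C10 methyl and (1S)-1-hydroxyethyl, C3 methylidene | C[C@H](O)[C@@]1(C)[C@@H]2[C@@H](O)CC(=C)[C@H]1[C@@H]2C(C)(C)CO | intermediate
20 | keto aldehyde with C1 ketone and exocyclic C3 methylidene | CC(=O)[C@@]1(C)[C@@H]2C(=O)CC(=C)[C@H]1[C@@H]2C(C)(C)C=O | intermediate (not isolated)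
21 | bicyclo[3.1.1]hept-3-en-2-one with acetyl and methyl on C10 and CMe2CHO on C5 (key-step precursor) | CC(=O)[C@@]1(C)[C@@H]2C(=O)C=C(C)[C@H]1[C@@H]2C(C)(C)C=O | intermediate
22 | tiglaldehyde, (E)-2-methylbut-2-enal | C/C=C(\C)C=O | starting material
23 | C7 aldolate of the cyclised β-hydroxy ketone (metal alkoxide, shown as lithium salt) | [Li+].[O-][C@@H]1CC(=O)[C@@]2(C)[C@@H]3C(=O)C=C(C)[C@H]2[C@@H]3C1(C)C | intermediate (not isolated)
24 | hemiacetal alkoxide of 23 with tiglaldehyde (hemiacetal carbon not assigned) | [Li+].C/C=C(\C)C([O-])O[C@@H]1CC(=O)[C@@]2(C)[C@@H]3C(=O)C=C(C)[C@H]2[C@@H]3C1(C)C | intermediate (not isolated)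
25 | longipinenone C7 tiglate with free C9 alcohol (O7 and O9 anti) | C/C=C(\C)C(=O)O[C@@H]1C[C@@H](O)[C@@]2(C)[C@@H]3C(=O)C=C(C)[C@H]2[C@@H]3C1(C)C | intermediate
26 | 3-methylbut-2-enoic acid | CC(C)=CC(=O)O | starting material
27 | 3-methylbut-2-enoic 2,4,6-trichlorobenzoic anhydride | CC(C)=CC(=O)OC(=O)c1c(Cl)cc(Cl)cc1Cl | intermediate (not isolated)
28 | CNP0257816.1 (C7 tiglate, C9 senecioate) | C/C=C(\C)C(=O)O[C@@H]1C[C@@H](OC(=O)C=C(C)C)[C@@]2(C)[C@@H]3C(=O)C=C(C)[C@H]2[C@@H]3C1(C)C | target

**Step count**

Total: 15 steps. Longest linear sequence: 14 steps (steps 1–3 and 5–15); step 4 prepares the dienolate on a side branch.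

**Steps most likely to fail**

Step 14. Hydride transfer from the hemiacetal of a conjugated aldehyde may be too slow to drain the aldol equilibrium, the complex may not discriminate between the two interconverting aldolates (poor C7 selectivity), or intermolecular condensation of 21 with 22 may take over. The fallback sets out from 21 and comes back at 25, and separates the two events with known chemistry. 21 is cyclised through the kinetic methyl ketone enolate (LiN(SiMe3)2, THF, −78 °C) to the two β-hydroxy ketones: the 7-hydroxy-9-ketone with the hydroxyl on the C4 side F1 and its C7 epimer F2. After chromatographic separation F2 is fed back by retro-aldol/aldol equilibration with catalytic KOtBu. F1 is then submitted to Evans–Tishchenko reduction with 22 and catalytic SmI2 in THF at −10 °C, which gives the anti product with the tigloyl group on O7, that is 25.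

Step 8. The alkene is flanked by two allylic oxygens, one of them an ester, and may be too weak a nucleophile, so that the ketene oligomerises; facial discrimination by the C1 silyl ether may also be incomplete. The fallback sets out from 10 and comes back at 13, and replaces the ester on O9 by a silyl ether for the cycloaddition. K2CO3 in methanol cleaves the isobutyrate to the 8-hydroxy acid F3. Et3SiCl and imidazole (silyl ester lost on aqueous work-up) give the 8-triethylsilyloxy acid F4. The same acid chloride/Et3N protocol then acts on a more electron-rich alkene with a bulkier C9 substituent and gives the C9 triethylsilyl ether cycloadduct F5. Pyridinium tosylate in methanol removes the triethylsilyl group selectively to give the C9 alcohol F6, and 2-methylpropanoyl chloride with pyridine and DMAP gives 13.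

Step 9. The tertiary lithium alkoxide is crowded by the C1 silyl ether and may not acylate before retro-aldol, silyl migration or ring cleavage sets in on warming. The fallback sets out from 13 and comes back at 18, and derivatises the tertiary oxygen intramolecularly. The aldol is run as before and quenched with acetic acid at −78 °C to give the C5-hydroxy lactone silyl ether F7. Bu4NF gives the C1,C5-diol F8, whose two hydroxyls sit on the same side. 1,1'-Thiocarbonyldiimidazole and DMAP in toluene at 80 °C enter through the unhindered C1 hydroxyl and close the six-membered cyclic thionocarbonate F9. Bu3SnH and AIBN then cleave the tertiary C5–O bond (the more substituted radical), and the remaining stannyl thiocarbonate on O1 falls apart on work-up to give 18.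

**Further compounds**

F1 | step 14 | cyclised β-hydroxy ketone, C7 hydroxyl on the C4 side, C9 ketone | O[C@@H]1CC(=O)[C@@]2(C)[C@@H]3C(=O)C=C(C)[C@H]2[C@@H]3C1(C)C
F2 | step 14 | C7 epimer of F1 | O[C@H]1CC(=O)[C@@]2(C)[C@@H]3C(=O)C=C(C)[C@H]2[C@@H]3C1(C)C
F3 | step 8 | (2E,5S,6E,8S)-5-[(tert-butyldimethylsilyl)oxy]-8-hydroxy-3,7-dimethylnona-2,6-dienoic acid | OC(=O)/C=C(\C)C[C@H](O[Si](C)(C)C(C)(C)C)/C=C(\C)[C@H](C)O
F4 | step 8 | (2E,5S,6E,8S)-5-[(tert-butyldimethylsilyl)oxy]-3,7-dimethyl-8-[(triethylsilyl)oxy]nona-2,6-dienoic acid | OC(=O)/C=C(\C)C[C@H](O[Si](C)(C)C(C)(C)C)/C=C(\C)[C@H](C)O[Si](CC)(CC)CC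
F5 | step 8 | analogue of 13 with a triethylsilyl ether on O9 | CC[Si](CC)(CC)O[C@@H](C)[C@@]1(C)[C@H]2C(=O)[C@@H]1C(=C)C[C@@H]2O[Si](C)(C)C(C)(C)C
F6 | step 8 | analogue of 13 with free C9 hydroxyl | O[C@@H](C)[C@@]1(C)[C@H]2C(=O)[C@@H]1C(=C)C[C@@H]2O[Si](C)(C)C(C)(C)C
F7 | step 9 | C5-hydroxy lactone with C1 silyl ether (protonated 15) | C[C@@H]1OC(=O)C(C)(C)[C@@]2(O)[C@@H]3C(=C)C[C@H](O[Si](C)(C)C(C)(C)C)[C@H]2[C@]13C
F8 | step 9 | C1,C5-dihydroxy lactone | C[C@@H]1OC(=O)C(C)(C)[C@@]2(O)[C@@H]3C(=C)C[C@H](O)[C@H]2[C@]13C
F9 | step 9 | cyclic thionocarbonate bridging O1 and O5 of the lactone | C[C@@H]1OC(=O)C(C)(C)[C@@]23OC(=S)O[C@H]4CC(=C)[C@@H]2[C@]1(C)[C@@H]34
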